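**Plan** (chain numbered C1 at the guaiacyl ring to C7 at the syringyl ring; the target is the syn-(3R,5S) diacetate)

1. Retrosynthesis first removes the two O-acetyl groups and masks both phenols as benzyl ethers, ties O3 and O5 into an all-cis 2-phenyl-1,3-dioxane, and reinstates C6=C7 as a styrene.
2. The acetal C–O bonds and the C5–O bond are then cut by an allylic transposition back to a C7 benzylic alcohol with a C5=C6 alkene. This is possible because O5 is 1,3 to the C3 carbinol and C5 lies two carbons from the syringyl ring: the C7 oxygen can move to C5 while the alkene slides to C6=C7 into conjugation with that ring, and O3/O5 fit one six-membered dioxane ring.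
3. The open-chain precursor is cut at C5=C6 (cross-metathesis), C3–C4 (allylation of the C1–C3 arm) and C6–C7 (vinyl addition to the syringyl aldehyde).
4. Forward: benzylation, allylation and vinylation give two terminal alkenes, metathesis joins the chain, the only ring (the temporary dioxane) closes in the transposition step, and alkene reduction, acetal hydrolysis, acetylation and debenzylation finish the synthesis.
5. Stereochemistry: C3 (R) comes from catalyst-controlled iridium allylation; C5 is relayed from C3 under thermodynamic control in the reversible transposition/acetalisation; the C7 carbinol configuration and the alkene geometry of the precursor do not matter.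

Key step: step 6

Assumption: the iridium catalyst built from (S)-Cl,MeO-BIPHEP is taken to deliver the (3R)-carbinol 5 (allyl outranks the arylethyl arm in the CIP sense); if the facial sense proves to be the reverse, the mirror-image ligand is used.

**Step 1**
Reactants: 1 3-(4-hydroxy-3-methoxyphenyl)propan-1-ol
Product: 2 3-[4-(benzyloxy)-3-methoxyphenyl]propan-1-ol
Conditions: BnBr (1.05 equiv), K2CO3, acetone, reflux
Reagents that add atoms: benzyl bromide, BrCc1ccccc1
Why: Williamson etherification; K2CO3 deprotonates only the phenol, so the phenoxide is benzylated and the primary alcohol is left free.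

**Step 2**
Reactants: 2 3-[4-(benzyloxy)-3-methoxyphenyl]propan-1-ol; 3 allyl acetate
Product: 5 (3R)-1-[4-(benzyloxy)-3-methoxyphenyl]hex-5-en-3-ol, via 3-[4-(benzyloxy)-3-methoxyphenyl]propanal 4 (not isolated)
Conditions: [Ir(cod)Cl]2 (2.5 mol %), (S)-Cl,MeO-BIPHEP (5 mol %), 4-chloro-3-nitrobenzoic acid (10 mol %), Cs2CO3 (20 mol %), allyl acetate (2 equiv), THF, 100 °C, sealed tube
Reagents that add atoms: none
Why: Krische iridium-catalysed transfer-hydrogenative allylation, in which the cyclometallated π-allyliridium benzoate dehydrogenates 2 to aldehyde 4 and adds the allyl group through a closed chair transition state whose aldehyde face is fixed by the chiral bisphosphine, setting C3 as R.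

**Step 3**
Reactants: 6 syringaldehyde
Product: 7 4-(benzyloxy)-3,5-dimethoxybenzaldehyde
Conditions: BnBr (1.1 equiv), K2CO3, DMF, 60 °C
Reagents that add atoms: benzyl bromide, BrCc1ccccc1
Why: Williamson etherification of an acidic, para-formyl-activated phenol; the aldehyde is inert to carbonate.

**Step 4**
Reactants: 7 4-(benzyloxy)-3,5-dimethoxybenzaldehyde; 8 vinylmagnesium bromide
Product: 9 rac-1-[4-(benzyloxy)-3,5-dimethoxyphenyl]prop-2-en-1-ol
Conditions: vinylMgBr (1.2 equiv), THF, 0 °C; aqueous work-up
Reagents that add atoms: none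
Why: Grignard 1,2-addition to an aromatic aldehyde; the racemic carbinol is acceptable because this carbon (C7) becomes sp2 in step 6.

**Step 5**
Reactants: 5 (3R)-1-[4-(benzyloxy)-3-methoxyphenyl]hex-5-en-3-ol; 9 rac-1-[4-(benzyloxy)-3,5-dimethoxyphenyl]prop-2-en-1-ol
Product: 10 (2E,5R)-7-[4-(benzyloxy)-3-methoxyphenyl]-1-[4-(benzyloxy)-3,5-dimethoxyphenyl]hept-2-ene-1,5-diol (both C1 epimers; C1 here is C7 of the target chain)
Conditions: Hoveyda–Grubbs II (5 mol %), 9 (2.5 equiv), 1,4-benzoquinone (10 mol %), CH2Cl2, 40 °C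
Reagents that add atoms: none
Why: Olefin cross-metathesis of a type I homoallylic alcohol with an excess of a type II secondary allylic alcohol should give the E-alkene under thermodynamic control, with benzoquinone suppressing ruthenium-hydride isomerisation of the aryl vinyl carbinol.

**Step 6**
Reactants: 10 (2E,5R)-7-[4-(benzyloxy)-3-methoxyphenyl]-1-[4-(benzyloxy)-3,5-dimethoxyphenyl]hept-2-ene-1,5-diol
Product: 12 all-cis (2R,4R,6R)-4-{2-[4-(benzyloxy)-3-methoxyphenyl]ethyl}-6-{(E)-2-[4-(benzyloxy)-3,5-dimethoxyphenyl]ethenyl}-2-phenyl-1,3-dioxane, via transposed styryl diol 11 (not isolated)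
Conditions: Re2O7 (5 mol %), PhCH(OMe)2 (3 equiv), CH2Cl2, 0 °C → rt
Reagents that add atoms: benzaldehyde dimethyl acetal, COC(OC)c1ccccc1
Why: Re2O7 turns the C7 hydroxyl into a perrhenate ester that undergoes a polarised, chair-like [3,3] shift, placing oxygen on C5 and moving the alkene to C6=C7 in conjugation with the syringyl ring, while the same acidic medium exchanges benzaldehyde dimethyl acetal onto O3. The closest known reaction type is the Re(VII)-catalysed 1,3-transposition of 2-ene-1,5-diols with in situ benzylidene acetal trapping to syn-1,3-diol acetals. The 1,3-dioxane closes by acetalisation, a 6-endo-trig attack of the C5 hydroxyl of 11 on the benzylic oxocarbenium ion carried by O3, through a chair. Both new stereocentres, C5 and the acetal carbon, are set under thermodynamic control by the fixed C3 centre: C5–O ionisation/transposition and acetal exchange are reversible whereas the saturated C3–O bond cannot ionise, so both C7 epimers and any Z-alkene should drain into the chair with the arylethyl, styryl and phenyl groups all equatorial. The step needs regioselectivity (oxygen at C5, not C7), E geometry and suppression of stray cation capture (by methanol, or by O3 closing a dihydropyran); the first two follow from styrene conjugation and from the fact that only the transposed diol can form a six-membered acetal, the last from the reversibility of such captures at this electron-rich allylic position, low temperature and low catalyst loading.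

**Step 7**
Reactants: 12 all-cis (2R,4R,6R)-4-{2-[4-(benzyloxy)-3-methoxyphenyl]ethyl}-6-{(E)-2-[4-(benzyloxy)-3,5-dimethoxyphenyl]ethenyl}-2-phenyl-1,3-dioxane
Product: 13 all-cis (4R,6S)-4-{2-[4-(benzyloxy)-3-methoxyphenyl]ethyl}-6-{2-[4-(benzyloxy)-3,5-dimethoxyphenyl]ethyl}-2-phenyl-1,3-dioxane
Conditions: TsNHNH2 (6 equiv, portionwise), NaOAc (8 equiv), DME/H2O, reflux
Reagents that add atoms: none
Why: Diimide reduction; concerted syn transfer of H2 to the unpolarised C6=C7 alkene leaves the benzyl ethers and the allylic acetal C–O bond (both at risk under Pd/H2) untouched, and the C5 descriptor changes to S only through CIP priorities.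

**Step 8**
Reactants: 13 all-cis (4R,6S)-4-{2-[4-(benzyloxy)-3-methoxyphenyl]ethyl}-6-{2-[4-(benzyloxy)-3,5-dimethoxyphenyl]ethyl}-2-phenyl-1,3-dioxane
Product: 14 (3R,5S)-1-[4-(benzyloxy)-3-methoxyphenyl]-7-[4-(benzyloxy)-3,5-dimethoxyphenyl]heptane-3,5-diol
Conditions: AcOH/THF/H2O (3:1:1), 50 °C
Reagents that add atoms: none
Why: Acid-catalysed hydrolysis of the benzylidene acetal; with the alkene gone neither carbinol carbon is allylic, so no ionisation or epimerisation is expected, and aryl benzyl ethers are stable to aqueous acetic acid.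

**Step 9**
Reactants: 14 (3R,5S)-1-[4-(benzyloxy)-3-methoxyphenyl]-7-[4-(benzyloxy)-3,5-dimethoxyphenyl]heptane-3,5-diol
Product: 15 (3R,5S)-1-[4-(benzyloxy)-3-methoxyphenyl]-7-[4-(benzyloxy)-3,5-dimethoxyphenyl]heptane-3,5-diyl diacetate
Conditions: Ac2O (4 equiv), pyridine, DMAP (cat.), CH2Cl2, rt
Reagents that add atoms: acetic anhydride, CC(=O)OC(C)=O
Why: DMAP-catalysed acylation of the two secondary alcohols; both phenols are still benzyl-protected, so only the carbinol oxygens are acetylated, with retention at C3 and C5.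

**Step 10**
Reactants: 15 (3R,5S)-1-[4-(benzyloxy)-3-methoxyphenyl]-7-[4-(benzyloxy)-3,5-dimethoxyphenyl]heptane-3,5-diyl diacetate
Product: 16 (3R,5S)-1-(4-hydroxy-3-methoxyphenyl)-7-(4-hydroxy-3,5-dimethoxyphenyl)heptane-3,5-diyl diacetate (CNP0327377.1)
Conditions: H2 (1 atm), 10 % Pd/C, EtOAc, rt
Reagents that add atoms: none
Why: Palladium-catalysed hydrogenolysis of the two aryl benzyl ethers under neutral conditions; secondary alkyl acetates are inert and no acyl migration to the freed phenols is expected without base.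

**Compound list**

1 | 3-(4-hydroxy-3-methoxyphenyl)propan-1-ol (dihydroconiferyl alcohol) | COc1cc(CCCO)ccc1O | starting material
2 | 3-[4-(benzyloxy)-3-methoxyphenyl]propan-1-ol | COc1cc(CCCO)ccc1OCc1ccccc1 | intermediate
3 | allyl acetate | C=CCOC(C)=O | starting material
4 | 3-[4-(benzyloxy)-3-methoxyphenyl]propanal | COc1cc(CCC=O)ccc1OCc1ccccc1 | intermediate
5 | (3R)-1-[4-(benzyloxy)-3-methoxyphenyl]hex-5-en-3-ol | COc1cc(CC[C@H](CC=C)O)ccc1OCc1ccccc1 | intermediate
6 | syringaldehyde | COc1cc(C=O)cc(OC)c1O | starting material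
7 | 4-(benzyloxy)-3,5-dimethoxybenzaldehyde | COc1cc(C=O)cc(OC)c1OCc1ccccc1 | intermediate
8 | vinylmagnesium bromide | C=C[Mg]Br | starting material
9 | rac-1-[4-(benzyloxy)-3,5-dimethoxyphenyl]prop-2-en-1-ol | COc1cc(C(O)C=C)cc(OC)c1OCc1ccccc1 | intermediate
10 | (2E,5R)-7-[4-(benzyloxy)-3-methoxyphenyl]-1-[4-(benzyloxy)-3,5-dimethoxyphenyl]hept-2-ene-1,5-diol (C1 epimers) | COc1cc(CC[C@H](C/C=C/C(O)c2cc(OC)c(OCc3ccccc3)c(OC)c2)O)ccc1OCc1ccccc1 | intermediate
11 | (1E,5R)-7-[4-(benzyloxy)-3-methoxyphenyl]-1-[4-(benzyloxy)-3,5-dimethoxyphenyl]hept-1-ene-3,5-diol (C3 epimers, equilibrating) | COc1cc(CC[C@@H](O)CC(O)/C=C/c2cc(OC)c(OCc3ccccc3)c(OC)c2)ccc1OCc1ccccc1 | intermediate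
12 | all-cis (2R,4R,6R)-4-{2-[4-(benzyloxy)-3-methoxyphenyl]ethyl}-6-{(E)-2-[4-(benzyloxy)-3,5-dimethoxyphenyl]ethenyl}-2-phenyl-1,3-dioxane | COc1cc(CC[C@@H]2C[C@H](/C=C/c3cc(OC)c(OCc4ccccc4)c(OC)c3)O[C@H](c3ccccc3)O2)ccc1OCc1ccccc1 | intermediate
13 | all-cis (4R,6S)-4-{2-[4-(benzyloxy)-3-methoxyphenyl]ethyl}-6-{2-[4-(benzyloxy)-3,5-dimethoxyphenyl]ethyl}-2-phenyl-1,3-dioxane | COc1cc(CC[C@@H]2C[C@H](CCc3cc(OC)c(OCc4ccccc4)c(OC)c3)O[C@H](c3ccccc3)O2)ccc1OCc1ccccc1 | intermediate
14 | (3R,5S)-1-[4-(benzyloxy)-3-methoxyphenyl]-7-[4-(benzyloxy)-3,5-dimethoxyphenyl]heptane-3,5-diol | COc1cc(CC[C@H](C[C@H](CCc2cc(OC)c(OCc3ccccc3)c(OC)c2)O)O)ccc1OCc1ccccc1 | intermediate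
15 | (3R,5S)-1-[4-(benzyloxy)-3-methoxyphenyl]-7-[4-(benzyloxy)-3,5-dimethoxyphenyl]heptane-3,5-diyl diacetate | COc1cc(CC[C@H](C[C@H](CCc2cc(OC)c(OCc3ccccc3)c(OC)c2)OC(C)=O)OC(C)=O)ccc1OCc1ccccc1 | intermediate
16 | (3R,5S)-1-(4-hydroxy-3-methoxyphenyl)-7-(4-hydroxy-3,5-dimethoxyphenyl)heptane-3,5-diyl diacetate | COc1cc(CC[C@H](C[C@H](CCc2cc(OC)c(O)c(OC)c2)OC(C)=O)OC(C)=O)ccc1O | target

**Total step count:** 10
**Longest linear sequence:** 8 steps (steps 1, 2, 5, 6, 7, 8, 9, 10; the branch through steps 3 and 4 is equally long)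

**Steps most likely to fail**

Step 6. The delocalised allyl cation may be captured irreversibly by methanol, by O3 (dihydropyran closure) or by an arene. Equilibration may also stall at a mixture of acetal diastereomers. The fallback sets out from 5 and builds the syn diol without any allylic cation. Boc2O/DMAP converts 5 into the tert-butyl carbonate F1. Iodocarbonate cyclisation (IBr, toluene, −85 °C) should give the cis iodo carbonate F2 with the C5 oxygen delivered syn to C3. K2CO3 in methanol then gives the syn epoxy alcohol F3. In parallel, 7 is reduced with NaBH4 to the benzyl alcohol F4, converted with SOCl2 into the benzyl chloride F5, and this is turned with magnesium into the benzylic Grignard reagent F6. Copper(I)-catalysed opening of F3 at its terminal carbon with F6 (2.5 equiv, THF, −40 °C) forms the C6–C7 bond. The route is rejoined at diol 14, bypassing steps 5 to 8.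

Step 5. Ruthenium-hydride isomerisation of the aryl vinyl carbinol to the ethyl ketone and homodimerisation of the homoallylic alcohol may erode the cross-coupling. The fallback sets out from 9 and removes the isomerisable carbinol before metathesis. MnO2 in CH2Cl2 oxidises 9 to the aryl vinyl ketone F7. Cross-metathesis of F7 with 5 (Hoveyda–Grubbs II, CH2Cl2, 40 °C) should give the E hydroxy enone F8. Luche reduction (NaBH4, CeCl3·7H2O, MeOH, −20 °C) then gives the epimeric allylic alcohols and the route is rejoined at 10.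

Step 2. Enantiofacial control may be insufficient or of the opposite sense, or the redox-neutral coupling may stall. The fallback sets out from 2 and separates oxidation from allylation. Parikh–Doering oxidation (SO3·pyridine, DMSO, Et3N) gives aldehyde 4, now isolated. Brown allylboration with commercial (−)-Ipc2B(allyl) (the reagent from (+)-α-pinene, expected to give the R carbinol with this priority pattern; Et2O, −78 °C, then NaOH/H2O2) returns to the route at 5. No new compound arises (F0).

**Further compounds**

F1 | step 6 | tert-butyl (3R)-1-[4-(benzyloxy)-3-methoxyphenyl]hex-5-en-3-yl carbonate | COc1cc(CC[C@H](CC=C)OC(=O)OC(C)(C)C)ccc1OCc1ccccc1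
F2 | step 6 | (4R,6R)-4-{2-[4-(benzyloxy)-3-methoxyphenyl]ethyl}-6-(iodomethyl)-1,3-dioxan-2-one | COc1cc(CC[C@@H]2C[C@H](CI)OC(=O)O2)ccc1OCc1ccccc1
F3 | step 6 | (2R)-4-[4-(benzyloxy)-3-methoxyphenyl]-1-[(2R)-oxiran-2-yl]butan-2-ol | COc1cc(CC[C@@H](O)C[C@@H]2CO2)ccc1OCc1ccccc1
F4 | step 6 | [4-(benzyloxy)-3,5-dimethoxyphenyl]methanol | COc1cc(CO)cc(OC)c1OCc1ccccc1
F5 | step 6 | 2-(benzyloxy)-5-(chloromethyl)-1,3-dimethoxybenzene | COc1cc(CCl)cc(OC)c1OCc1ccccc1
F6 | step 6 | [4-(benzyloxy)-3,5-dimethoxybenzyl]magnesium chloride | COc1cc(C[Mg]Cl)cc(OC)c1OCc1ccccc1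
F7 | step 5 | 1-[4-(benzyloxy)-3,5-dimethoxyphenyl]prop-2-en-1-one | COc1cc(C(=O)C=C)cc(OC)c1OCc1ccccc1
F8 | step 5 | (2E,5R)-7-[4-(benzyloxy)-3-methoxyphenyl]-1-[4-(benzyloxy)-3,5-dimethoxyphenyl]-5-hydroxyhept-2-en-1-one | COc1cc(CC[C@H](C/C=C/C(=O)c2cc(OC)c(OCc3ccccc3)c(OC)c2)O)ccc1OCc1ccccc1
F0 | step 2 | none | none
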